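## Structural features

The target is a 3,4-dihydroisocoumarin: benzene ring A is fused through C4a and C8a to the δ-lactone ring B (C1, O2, C3, C4). Ring A carries a free phenol at C8, peri to the lactone carbonyl, so that C8–OH, C8a–C1 and C4a–C4 together form a 6-alkylsalicylate. The only stereocentre is C3 (R). It bears the lactone oxygen and an unbranched (1E,3E)-heptadeca-1,3-dienyl chain and has no stereogenic neighbour, so its configuration must be controlled absolutely. The C3–O2 bond is a dienylic ester bond that can ionise under acid or with zerovalent palladium; the diene can lose its geometry, the lactone is open to base and the phenol is acidic. The difficulty therefore lies less in the ring system than in joining an enantiopure C3 to an (E,E)-diene without disturbing either. The key step uses the fact that C7, C8, C8a and C1 map onto an acetoacetate unit, while C6, C5 and C4a (with C4 and the C3 side chain attached) map onto a β-ketoacetal as 1,3-dielectrophile.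

## Logic of the disconnections

**26 ⇒ 25.** The lactone bond C1–O2 is cut and O2 is capped as a silyl ether. In 25 the C3 oxygen is not a leaving group and C1 is a methyl ester, so the sensitive dienylic lactone exists only in the last flask. The forward step must remove silicon and close ring B without acid and without breaking the C3–O bond.

**25 ⇒ 18 + 23.** The C1'=C2' double bond next to C3 is cut. This divides the molecule into the aromatic head 18, which holds all heteroatoms and the stereocentre, and the lipid tail 23, whose second alkene already has its geometry. Olefinating the open-chain silyl ether, not a 3-formyl lactone, avoids an α-acyloxy aldehyde, which is more easily epimerised and whose adduct alkoxide could take up the neighbouring acyl group. The forward step must form the new alkene E, keep the α-oxygenated aldehyde configurationally intact and cope with the free phenol.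

**23 ⇒ 22 ⇒ 21 ⇒ 20 ⇒ 19.** The sulfone is traced to the sulfide (S–O bonds), the C–S bond to an allylic alcohol, the alcohol to an ester, and the C3'=C4' bond to 19 by a phosphonate olefination. All are routine; the demands are E geometry in the olefination and S-alkylation without allylic transposition.

**18 ⇒ 17 ⇒ 16.** No skeletal bond is cut: the formyl group is traced to the primary alcohol and this to its benzyl ether, which is chosen to survive the Lewis acid of the ring synthesis. The forward steps need a hydrogenolysis that spares the silyl ether and an oxidation that spares the phenol.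

**16 ⇒ 4 + 13.** Ring A is cut at C6–C7 and C4a–C8a. This removes the arene and leaves two acyclic pieces, one of them achiral, and it delivers the C8 hydroxyl free, so no phenol deprotection is needed. The forward step must pair the diene terminus with the acetal carbon and the central carbon with the ketone, and must leave the β-silyloxy group of 13 in place.

**4 ⇒ 2 ⇒ 1.** Two O–Si bonds are cut in turn; the forward steps are enol silylation and γ-deprotonation/silylation.

**13 ⇒ 12 ⇒ 11.** The ketone is masked as a dithioacetal and the silyl ether is traced to the alcohol. The forward unmasking must spare the dimethyl acetal and the silyl ether.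

**11 ⇒ 8 + 9, and 8 ⇒ 5 + 6.** The bond between the carbonyl carbon and the methylene next to the stereocentre (C3–C4 of the hexanone chain of 13) is cut by epoxide opening, and C2–C3 by alkylation. The stereocentre is thus bought with 9 in enantiopure form and is not made by an asymmetric aldol reaction, whose enantioselectivity with a methyl ketone would be uncertain. The forward steps need an acyl anion equivalent that tolerates the acetal and attacks the unsubstituted epoxide carbon.

## Other disconnections considered

**Alternative 1:** The cut passes through C3–C4 and O2–C1, so ring B and the C3 stereocentre would arise together from the homophthalic anhydride A1 and the dienal A2.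
- Forward step: the enol of A1, held by a bifunctional cinchona squaramide, would add through C4 to the formyl carbon of A2; the new alkoxide would close onto the aryl-bound carbonyl to give the trans acid A3, with C3 as in the target.
- In favour: one catalytic step would give ring B, the stereocentre and the whole carbon skeleton from two simple partners, and ring A would be bought. On convergence and step count this design is the better one.
- Against: this mode of addition is best established for aryl aldehydes; with A2, competing conjugate addition and weaker facial control must be expected. The C4 carboxyl of A3 is an arylacetic acid, not a β-keto acid, so its removal needs a radical or forcing thermal decarboxylation. A radical or carbanion at C4 sits β to the C3–O2 bond and can open ring B. The acetal on O8 would then have to be cleaved by acid next to the ionisable C3–O2 bond.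
- Comparison: the alternative makes the stereocentre by catalysis where the chosen plan buys it, and it places its main hazards after the diene is present, where the chosen plan builds its ring before. Both ring closures are ionic additions to carbonyl groups, and the two are equal in needing no metal catalyst.

**Alternative 2:** The cut removes C8–C8a and C4a–C5 of ring A, giving the ynoate A4 and the diene A5 as precursors of the benzoate A6.
- Forward step: thermal [4+2] addition of A5 across the triple bond of A4, followed by a cycloreversion that expels the two-carbon bridge.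
- In favour: the conditions are neutral and reagent-free, so no Lewis acid reaches the silyloxy stereocentre; on this point it is better than the chosen key step. Regiocontrol by the methoxy group is as dependable as that by the acetal, each route forms two C–C bonds and one ring, and the stereocentre is a spectator in both; here the two are equal. A4 comes from the same chiral pool in about as many steps as 13.
- Against: the temperature is well above 150 °C, A5 is normally an isomer mixture used in excess, and the C8 oxygen emerges as a methyl ether. The extra Lewis-acidic demethylation suits silyl ethers poorly and makes the route one step longer.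
- Comparison: the mechanism is simpler (concerted, no ionic intermediates), the step economy slightly worse. A variant of this disconnection is kept as the reserve for step 7.

**Alternative 3:** The cut passes through C4–C4a and O2–C3, so the iodo acid A7 and the triene A8 would give the lactone A9 in a single palladium-catalysed heteroannulation.
- Forward step: zerovalent palladium with a chiral phosphine would insert into the C–I bond of A7, the aryl group would add to the CH2 terminus of A8, and the carboxylate would attack the resulting allylpalladium at C3.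
- In favour: ring B, the stereocentre and the complete side chain would be formed at once, one deprotection from the target. On step economy and convergence it is clearly better than the chosen plan.
- Against: the enantioselectivity would have to come from the ligand during C–O bond formation on an allyl system that extends over five carbons and can equilibrate, so both the site and the face of attack are open. The 2,6-disubstituted aryl iodide is hindered. A9 is itself a dienylic ester that the same zerovalent palladium can re-ionise. A8 is prone to polymerise. The last step would again be an acidic acetal cleavage next to the C3–O2 bond.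
- Comparison: the alternative makes a bond at C3 under catalysis, whereas the chosen plan forms or breaks no bond at C3 after the epoxide opening. It is organometallic and catalytic where the chosen plan is ionic and stoichiometric, and it is far shorter. The chosen plan is longer, but its absolute configuration does not depend on an unproven catalyst–substrate match.

Key step: step 7

Assumption: the enol ethers 2, 3 and 4 are handled as mixtures of double-bond isomers, because their geometry is erased in step 7. Their SMILES carry no alkene descriptor, and 14 and 15 are diastereomer mixtures at the centres lost on aromatisation.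

## Route

Step 1
Reactants: 1 methyl acetoacetate
Product: 2 methyl 3-(trimethylsilyloxy)but-2-enoate
Conditions: Me3SiCl, Et3N, hexane, rt
Reagents that add atoms: chlorotrimethylsilane, C[Si](C)(C)Cl
Why: The enol form of the β-ketoester is O-silylated by chlorosilane and amine base (silyl enol ether formation), giving the conjugated mono-silyl enol ether.

Step 2
Reactants: 2 methyl 3-(trimethylsilyloxy)but-2-enoate
Product: 4 1-methoxy-1,3-bis(trimethylsilyloxy)buta-1,3-diene, via lithium dienolate 3 (not isolated)
Conditions: LiN(iPr)2, THF, −78 °C; Me3SiCl, −78 °C → rt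
Reagents that add atoms: chlorotrimethylsilane, C[Si](C)(C)Cl
Why: The amide base removes a γ-proton of the vinylogous ester to give dienolate 3, and O-silylation of this anion by the hard chlorosilane should give the bis-silyl dienolate (silyl ketene acetal formation).

Step 3
Reactants: 5 1,3-dithiane; 6 2-bromo-1,1-dimethoxyethane
Product: 8 2-(2,2-dimethoxyethyl)-1,3-dithiane, via 2-lithio-1,3-dithiane 7 (not isolated)
Conditions: n-BuLi, THF, −30 °C; 6, −30 °C → rt
Reagents that add atoms: none
Why: Corey–Seebach alkylation: the sulfur-stabilised anion 7 displaces bromide from the primary halide by an SN2 reaction, and the acetal is inert to the organolithium.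

Step 4
Reactants: 8 2-(2,2-dimethoxyethyl)-1,3-dithiane; 9 (2R)-2-[(benzyloxy)methyl]oxirane
Product: 11 (2R)-1-(benzyloxy)-3-[2-(2,2-dimethoxyethyl)-1,3-dithian-2-yl]propan-2-ol, via 2-lithiodithiane 10 (not isolated)
Conditions: n-BuLi, THF, −25 °C; 9, −25 → 0 °C; aq. NH4Cl
Reagents that add atoms: none
Why: Corey–Seebach epoxide opening: anion 10 attacks the unsubstituted epoxide carbon by an SN2 reaction, so the C–O bond at the stereocentre is untouched and the R configuration of 9 passes unchanged into 11. The acetal oxygens are not β to the carbanion, so elimination is not possible.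

Step 5
Reactants: 11 (2R)-1-(benzyloxy)-3-[2-(2,2-dimethoxyethyl)-1,3-dithian-2-yl]propan-2-ol
Product: 12 tert-butyl{[(2R)-1-(benzyloxy)-3-[2-(2,2-dimethoxyethyl)-1,3-dithian-2-yl]propan-2-yl]oxy}dimethylsilane
Conditions: TBSCl, imidazole, DMF, rt
Reagents that add atoms: tert-butyldimethylsilyl chloride, CC(C)(C)[Si](C)(C)Cl
Why: Silylation of a secondary alcohol with silyl chloride and imidazole; these mildly basic conditions leave the dimethyl acetal and the dithiane alone, and the bulky ether later keeps O5 from closing onto C1.

Step 6
Reactants: 12 tert-butyl{[(2R)-1-(benzyloxy)-3-[2-(2,2-dimethoxyethyl)-1,3-dithian-2-yl]propan-2-yl]oxy}dimethylsilane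
Product: 13 (5R)-6-(benzyloxy)-5-(tert-butyldimethylsilyloxy)-1,1-dimethoxyhexan-3-one
Conditions: MeI, CaCO3, MeCN/H2O (9:1), 45 °C
Reagents that add atoms: water, O
Why: S-Methylation turns the dithiane into a leaving group and water then gives the ketone (alkylative dithioacetal hydrolysis). CaCO3 takes up the HI formed, so the acetal, the silyl ether and the β-silyloxy ketone should stay intact.

Step 7
Reactants: 4 1-methoxy-1,3-bis(trimethylsilyloxy)buta-1,3-diene; 13 (5R)-6-(benzyloxy)-5-(tert-butyldimethylsilyloxy)-1,1-dimethoxyhexan-3-one
Product: 16 methyl 2-[(2R)-3-(benzyloxy)-2-(tert-butyldimethylsilyloxy)propyl]-6-hydroxybenzoate, via acyclic enol silyl ether 14 (not isolated), via cyclic aldol 15 (not isolated)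
Conditions: TiCl4 (1.1 equiv) added to 4 + 13, CH2Cl2, −78 → −20 °C; aq. NaHCO3
Reagents that add atoms: none
Why: TiCl4 ionises the dimethyl acetal of 13 to an oxocarbenium ion, which the terminal CH2 of 4 attacks in a Mukaiyama-type addition to give 14 (bond C6–C7). The remaining β-ketoester enol ether of 14 then adds through its central carbon to the titanium-activated ketone, a 6-(enolendo)-exo-trig aldol closure that gives 15 (bond C4a–C8a). β-Elimination of water and of methanol from 15 and enolisation of the resulting dienone should deliver ring A with the C8 hydroxyl free. The closest known reaction type is the TiCl4-mediated [3+3] cycloaromatisation of 1,3-bis(silyloxy)-1,3-dienes with β-ketoacetals, which gives 6-alkylsalicylates. No stereocentre is formed, and the C5 stereocentre of 13 is a spectator because its C–O bond takes no part. The required regiochemistry (diene terminus to acetal carbon, central carbon to ketone) follows from the higher electrophilicity of the oxocarbenium ion and the higher nucleophilicity of the diene terminus. The required chemoselectivity is retention of the β-silyloxy group, which the bulky silyl group, the low temperature and the addition of TiCl4 to the premixed partners should secure.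

Step 8
Reactants: 16 methyl 2-[(2R)-3-(benzyloxy)-2-(tert-butyldimethylsilyloxy)propyl]-6-hydroxybenzoate
Product: 17 methyl 2-[(2R)-2-(tert-butyldimethylsilyloxy)-3-hydroxypropyl]-6-hydroxybenzoate
Conditions: H2 (1 atm), Pd/C, EtOAc, rt
Reagents that add atoms: none
Why: Hydrogenolysis of the benzyl ether over Pd/C; in a neutral aprotic solvent the secondary silyl ether, the methyl ester and the phenol are not affected, and no other reducible group is present.

Step 9
Reactants: 17 methyl 2-[(2R)-2-(tert-butyldimethylsilyloxy)-3-hydroxypropyl]-6-hydroxybenzoate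
Product: 18 methyl 2-[(2R)-2-(tert-butyldimethylsilyloxy)-3-oxopropyl]-6-hydroxybenzoate
Conditions: Dess–Martin periodinane, NaHCO3, CH2Cl2, 0 °C → rt
Reagents that add atoms: none
Why: Dess–Martin oxidation of the primary alcohol stops at the aldehyde and is run buffered, so the α-silyloxy stereocentre should not epimerise. The phenol is deactivated by the ortho ester and its hydrogen bond and is not expected to be oxidised; 18 is used at once.

Step 10
Reactants: 19 tetradecanal
Product: 20 ethyl (2E)-hexadec-2-enoate
Conditions: (EtO)2P(O)CH2CO2Et, NaH, THF, 0 °C → rt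
Reagents that add atoms: triethyl phosphonoacetate, CCOC(=O)CP(=O)(OCC)OCC
Why: Horner–Wadsworth–Emmons olefination of an unbranched aldehyde with a stabilised phosphonate anion; reversible addition favours the E-enoate.

Step 11
Reactants: 20 ethyl (2E)-hexadec-2-enoate
Product: 21 (2E)-hexadec-2-en-1-ol
Conditions: iBu2AlH, CH2Cl2, −78 → 0 °C; aq. Rochelle salt
Reagents that add atoms: none
Why: The aluminium hydride reduces the conjugated ester by 1,2-hydride delivery to the allylic alcohol without touching the alkene, whose geometry is retained.

Step 12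
Reactants: 21 (2E)-hexadec-2-en-1-ol
Product: 22 5-[(2E)-hexadec-2-en-1-ylsulfanyl]-1-phenyl-1H-tetrazole
Conditions: 1-phenyl-1H-tetrazole-5-thiol, PPh3, DIAD, THF, 0 °C → rt
Reagents that add atoms: 1-phenyl-1H-tetrazole-5-thiol, Sc1nnnn1-c1ccccc1
Why: Mitsunobu reaction: the acidic thiol displaces the activated primary allylic oxygen by an SN2 reaction at C1, so the E-alkene stays in place.

Step 13
Reactants: 22 5-[(2E)-hexadec-2-en-1-ylsulfanyl]-1-phenyl-1H-tetrazole
Product: 23 5-[(2E)-hexadec-2-en-1-ylsulfonyl]-1-phenyl-1H-tetrazole
Conditions: (NH4)6Mo7O24·4H2O (cat.), 30% H2O2, EtOH, 0 °C → rt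
Reagents that add atoms: hydrogen peroxide, OO
Why: Molybdate-catalysed oxidation with H2O2 takes the sulfide through the sulfoxide to the sulfone; this system is not expected to epoxidise an unactivated disubstituted alkene at this temperature.

Step 14
Reactants: 18 methyl 2-[(2R)-2-(tert-butyldimethylsilyloxy)-3-oxopropyl]-6-hydroxybenzoate; 23 5-[(2E)-hexadec-2-en-1-ylsulfonyl]-1-phenyl-1H-tetrazole
Product: 25 methyl 2-[(2R,3E,5E)-2-(tert-butyldimethylsilyloxy)nonadeca-3,5-dien-1-yl]-6-hydroxybenzoate, via potassium sulfonyl carbanion 24 (not isolated)
Conditions: 23 (2.3 equiv), KN(SiMe3)2 (2.2 equiv), 18-crown-6, THF, −78 °C; then 18, −78 °C → rt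
Reagents that add atoms: none
Why: Julia–Kocienski olefination: anion 24 adds to the aldehyde, the alkoxide transfers the tetrazolyl group from sulfur to oxygen (Smiles rearrangement) and anti-elimination forms the C3=C4 alkene; the E isomer should be favoured by the crown-ether-complexed potassium counter-ion, which makes the addition reversible. One equivalent of 24 is spent on the phenol, hence the excess. The α-oxygen is a silyl ether, so no acyl shift can compete with the Smiles step and the C2 stereocentre should keep its configuration.

Step 15
Reactants: 25 methyl 2-[(2R,3E,5E)-2-(tert-butyldimethylsilyloxy)nonadeca-3,5-dien-1-yl]-6-hydroxybenzoate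
Product: 26 (3R)-3-[(1E,3E)-heptadeca-1,3-dien-1-yl]-8-hydroxy-3,4-dihydro-1H-isochromen-1-one
Conditions: Bu4NF, THF, 0 °C → rt; aq. NH4Cl
Reagents that add atoms: none
Why: Fluoride cleaves the O–Si bond and the C3 alkoxide closes ring B by intramolecular acyl substitution on the methyl ester (6-exo-trig lactonisation). The C3–O bond is not broken, so the R configuration is retained, and the basic medium cannot ionise the dienylic C–O bond.

## Compound list

1 | methyl acetoacetate | CC(=O)CC(=O)OC | starting material
2 | methyl 3-(trimethylsilyloxy)but-2-enoate | CC(O[Si](C)(C)C)=CC(=O)OC | intermediate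
3 | lithium 1-methoxy-3-(trimethylsilyloxy)buta-1,3-dien-1-olate | COC(O[Li])=CC(=C)O[Si](C)(C)C | intermediate
4 | 1-methoxy-1,3-bis(trimethylsilyloxy)buta-1,3-diene | COC(O[Si](C)(C)C)=CC(=C)O[Si](C)(C)C | intermediate
5 | 1,3-dithiane | C1CSCSC1 | starting material
6 | 2-bromo-1,1-dimethoxyethane | COC(CBr)OC | starting material
7 | 2-lithio-1,3-dithiane | [Li]C1SCCCS1 | intermediate
8 | 2-(2,2-dimethoxyethyl)-1,3-dithiane | COC(CC1SCCCS1)OC | intermediate
9 | (2R)-2-[(benzyloxy)methyl]oxirane | c1ccccc1COC[C@H]1CO1 | starting material
10 | 2-(2,2-dimethoxyethyl)-2-lithio-1,3-dithiane | [Li]C1(CC(OC)OC)SCCCS1 | intermediate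
11 | (2R)-1-(benzyloxy)-3-[2-(2,2-dimethoxyethyl)-1,3-dithian-2-yl]propan-2-ol | c1ccccc1COC[C@H](O)CC1(CC(OC)OC)SCCCS1 | intermediate
12 | tert-butyl{[(2R)-1-(benzyloxy)-3-[2-(2,2-dimethoxyethyl)-1,3-dithian-2-yl]propan-2-yl]oxy}dimethylsilane | c1ccccc1COC[C@H](O[Si](C)(C)C(C)(C)C)CC1(CC(OC)OC)SCCCS1 | intermediate
13 | (5R)-6-(benzyloxy)-5-(tert-butyldimethylsilyloxy)-1,1-dimethoxyhexan-3-one | c1ccccc1COC[C@H](O[Si](C)(C)C(C)(C)C)CC(=O)CC(OC)OC | intermediate
14 | methyl (9R)-10-(benzyloxy)-9-(tert-butyldimethylsilyloxy)-5-methoxy-7-oxo-3-(trimethylsilyloxy)dec-2-enoate | COC(=O)C=C(O[Si](C)(C)C)CC(OC)CC(=O)C[C@@H](O[Si](C)(C)C(C)(C)C)COCc1ccccc1 | intermediate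
15 | methyl 2-[(2R)-3-(benzyloxy)-2-(tert-butyldimethylsilyloxy)propyl]-2-hydroxy-4-methoxy-6-oxocyclohexane-1-carboxylate | COC(=O)C1C(=O)CC(OC)CC1(O)C[C@@H](O[Si](C)(C)C(C)(C)C)COCc1ccccc1 | intermediate
16 | methyl 2-[(2R)-3-(benzyloxy)-2-(tert-butyldimethylsilyloxy)propyl]-6-hydroxybenzoate | c1ccccc1COC[C@H](O[Si](C)(C)C(C)(C)C)Cc1cccc(O)c1C(=O)OC | intermediate
17 | methyl 2-[(2R)-2-(tert-butyldimethylsilyloxy)-3-hydroxypropyl]-6-hydroxybenzoate | OC[C@H](O[Si](C)(C)C(C)(C)C)Cc1cccc(O)c1C(=O)OC | intermediate
18 | methyl 2-[(2R)-2-(tert-butyldimethylsilyloxy)-3-oxopropyl]-6-hydroxybenzoate | O=C[C@H](O[Si](C)(C)C(C)(C)C)Cc1cccc(O)c1C(=O)OC | intermediate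
19 | tetradecanal | CCCCCCCCCCCCCC=O | starting material
20 | ethyl (2E)-hexadec-2-enoate | CCCCCCCCCCCCC/C=C/C(=O)OCC | intermediate
21 | (2E)-hexadec-2-en-1-ol | CCCCCCCCCCCCC/C=C/CO | intermediate
22 | 5-[(2E)-hexadec-2-en-1-ylsulfanyl]-1-phenyl-1H-tetrazole | CCCCCCCCCCCCC/C=C/CSc1nnnn1-c1ccccc1 | intermediate
23 | 5-[(2E)-hexadec-2-en-1-ylsulfonyl]-1-phenyl-1H-tetrazole | CCCCCCCCCCCCC/C=C/CS(=O)(=O)c1nnnn1-c1ccccc1 | intermediate
24 | potassium (2E)-1-[(1-phenyl-1H-tetrazol-5-yl)sulfonyl]hexadec-2-en-1-ide | CCCCCCCCCCCCC/C=C/[CH-]S(=O)(=O)c1nnnn1-c1ccccc1.[K+] | intermediate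
25 | methyl 2-[(2R,3E,5E)-2-(tert-butyldimethylsilyloxy)nonadeca-3,5-dien-1-yl]-6-hydroxybenzoate | CCCCCCCCCCCCC/C=C/C=C/[C@H](O[Si](C)(C)C(C)(C)C)Cc1cccc(O)c1C(=O)OC | intermediate
26 | (3R)-3-[(1E,3E)-heptadeca-1,3-dien-1-yl]-8-hydroxy-3,4-dihydro-1H-isochromen-1-one | CCCCCCCCCCCCC/C=C/C=C/[C@H]1Cc2cccc(O)c2C(=O)O1 | target

## Step count and least certain steps

Total step count: 15. Longest linear sequence: 9 steps (3, 4, 5, 6, 7, 8, 9, 14, 15).

**Step 7 (key step).** What may go wrong: Lewis-acid-induced β-elimination or loss of the silyloxy group, capture of the oxocarbenium ion by O5 in place of the diene, or stalling before aromatisation.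
Fallback, setting out from 9 and returning at 16: 9 is opened with lithiated methyl propiolate (n-BuLi, BF3·OEt2, THF, −78 °C) to methyl (5R)-6-(benzyloxy)-5-hydroxyhex-2-ynoate F1. Silylation (TBSCl, imidazole, DMF) gives methyl (5R)-6-(benzyloxy)-5-(tert-butyldimethylsilyloxy)hex-2-ynoate F2. Heating F2 at about 170 °C with 1-(trimethylsilyloxy)cyclohexa-1,3-diene F3, made by thermodynamic silylation of cyclohex-2-enone (Me3SiCl, Et3N, DMF), should give the Alder–Rickert adduct methyl 3-[(2R)-3-(benzyloxy)-2-(tert-butyldimethylsilyloxy)propyl]-1-(trimethylsilyloxy)bicyclo[2.2.2]octa-2,5-diene-2-carboxylate F4. F4 loses its two-carbon bridge in the same operation to give methyl 2-[(2R)-3-(benzyloxy)-2-(tert-butyldimethylsilyloxy)propyl]-6-(trimethylsilyloxy)benzoate F5. Aqueous work-up cleaves the aryl silyl ether and the route is rejoined at 16.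

**Step 14.** What may go wrong: erosion of E selectivity at the new double bond, isomerisation of the allylic anion before it adds, or consumption of the anion by proton transfer from the phenol.
Fallback, setting out from 18 and returning at 25: Takai olefination (CrCl2, CHI3, THF) should convert 18 into methyl 2-[(2R,3E)-2-(tert-butyldimethylsilyloxy)-4-iodobut-3-en-1-yl]-6-hydroxybenzoate F6. Hydroboration of pentadec-1-yne with pinacolborane (Cp2Zr(H)Cl cat.) gives 4,4,5,5-tetramethyl-2-[(1E)-pentadec-1-en-1-yl]-1,3,2-dioxaborolane F7. Suzuki–Miyaura coupling of F6 with F7 (Pd(PPh3)4, aq. K3PO4, THF) joins the two alkenes with retention of both geometries and gives 25.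

**Step 6.** What may go wrong: hydrolysis of the dimethyl acetal alongside the dithioacetal, sluggish S-alkylation at the hindered dithiane, or β-elimination of the silyloxy group once the ketone is formed.
Fallback, setting out from 9 and returning at 13: opening of 9 with isopropenylmagnesium bromide (CuI cat., THF, −30 °C) gives (2R)-1-(benzyloxy)-4-methylpent-4-en-2-ol F8. Silylation (TBSCl, imidazole) gives tert-butyl{[(2R)-1-(benzyloxy)-4-methylpent-4-en-2-yl]oxy}dimethylsilane F9. Ozonolysis (O3, CH2Cl2, −78 °C; PPh3) gives (4R)-5-(benzyloxy)-4-(tert-butyldimethylsilyloxy)pentan-2-one F10. Kinetic enol silylation on the methyl side (LiN(iPr)2, Me3SiCl, THF, −78 °C) gives (4R)-5-(benzyloxy)-4-(tert-butyldimethylsilyloxy)-2-(trimethylsilyloxy)pent-1-ene F11. Mukaiyama-type addition of F11 to trimethyl orthoformate (BF3·OEt2, CH2Cl2, −78 °C) installs the acetal carbon and gives 13, with no thioacetal ever present beside the acetal.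

**Step 15.** What may go wrong: desilylation without ring closure, because the phenoxide formed under fluoride lowers the electrophilicity of the ester, or base-induced degradation of the dienyl carbinol on prolonged exposure.
Fallback, setting out from 25 and returning at 26: HF·pyridine buffered with pyridine (THF, 0 °C) removes the silyl group to give methyl 2-hydroxy-6-[(2R,3E,5E)-2-hydroxynonadeca-3,5-dien-1-yl]benzoate F12. Ti(OiPr)4 (toluene, 80 °C) then closes ring B by templated transesterification, again without breaking the C3–O bond, and gives 26.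

## Further compounds

F1 | step 7 | methyl (5R)-6-(benzyloxy)-5-hydroxyhex-2-ynoate | COC(=O)C#CC[C@@H](O)COCc1ccccc1
F2 | step 7 | methyl (5R)-6-(benzyloxy)-5-(tert-butyldimethylsilyloxy)hex-2-ynoate | COC(=O)C#CC[C@@H](O[Si](C)(C)C(C)(C)C)COCc1ccccc1
F3 | step 7 | 1-(trimethylsilyloxy)cyclohexa-1,3-diene | C[Si](C)(C)OC1=CC=CCC1
F4 | step 7 | methyl 3-[(2R)-3-(benzyloxy)-2-(tert-butyldimethylsilyloxy)propyl]-1-(trimethylsilyloxy)bicyclo[2.2.2]octa-2,5-diene-2-carboxylate (bridgehead mixture) | COC(=O)C1=C(C[C@@H](O[Si](C)(C)C(C)(C)C)COCc2ccccc2)C2C=CC1(O[Si](C)(C)C)CC2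
F5 | step 7 | methyl 2-[(2R)-3-(benzyloxy)-2-(tert-butyldimethylsilyloxy)propyl]-6-(trimethylsilyloxy)benzoate | c1ccccc1COC[C@H](O[Si](C)(C)C(C)(C)C)Cc1cccc(O[Si](C)(C)C)c1C(=O)OC
F6 | step 14 | methyl 2-[(2R,3E)-2-(tert-butyldimethylsilyloxy)-4-iodobut-3-en-1-yl]-6-hydroxybenzoate | I/C=C/[C@H](O[Si](C)(C)C(C)(C)C)Cc1cccc(O)c1C(=O)OC
F7 | step 14 | 4,4,5,5-tetramethyl-2-[(1E)-pentadec-1-en-1-yl]-1,3,2-dioxaborolane | CCCCCCCCCCCCC/C=C/B1OC(C)(C)C(C)(C)O1
F8 | step 6 | (2R)-1-(benzyloxy)-4-methylpent-4-en-2-ol | c1ccccc1COC[C@H](O)CC(C)=C
F9 | step 6 | tert-butyl{[(2R)-1-(benzyloxy)-4-methylpent-4-en-2-yl]oxy}dimethylsilane | c1ccccc1COC[C@H](O[Si](C)(C)C(C)(C)C)CC(C)=C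
F10 | step 6 | (4R)-5-(benzyloxy)-4-(tert-butyldimethylsilyloxy)pentan-2-one | c1ccccc1COC[C@H](O[Si](C)(C)C(C)(C)C)CC(C)=O
F11 | step 6 | (4R)-5-(benzyloxy)-4-(tert-butyldimethylsilyloxy)-2-(trimethylsilyloxy)pent-1-ene | c1ccccc1COC[C@H](O[Si](C)(C)C(C)(C)C)CC(=C)O[Si](C)(C)C
F12 | step 15 | methyl 2-hydroxy-6-[(2R,3E,5E)-2-hydroxynonadeca-3,5-dien-1-yl]benzoate | CCCCCCCCCCCCC/C=C/C=C/[C@H](O)Cc1cccc(O)c1C(=O)OC
A1 | alternative 1 | 8-(methoxymethoxy)-1H-isochromene-1,3(4H)-dione | COCOc1cccc2CC(=O)OC(=O)c12
A2 | alternative 1 | (2E,4E)-octadeca-2,4-dienal | CCCCCCCCCCCCC/C=C/C=C/C=O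
A3 | alternative 1 | trans-3-[(1E,3E)-heptadeca-1,3-dien-1-yl]-8-(methoxymethoxy)-1-oxo-3,4-dihydro-1H-isochromene-4-carboxylic acid (C3 as in the target) | CCCCCCCCCCCCC/C=C/C=C/[C@H]1[C@H](C(=O)O)c2cccc(OCOC)c2C(=O)O1
A4 | alternative 2 | methyl (5R)-5,6-bis(tert-butyldimethylsilyloxy)hex-2-ynoate | COC(=O)C#CC[C@@H](O[Si](C)(C)C(C)(C)C)CO[Si](C)(C)C(C)(C)C
A5 | alternative 2 | 1-methoxycyclohexa-1,3-diene | COC1=CC=CCC1
A6 | alternative 2 | methyl 2-[(2R)-2,3-bis(tert-butyldimethylsilyloxy)propyl]-6-methoxybenzoate | CC(C)(C)[Si](C)(C)OC[C@H](O[Si](C)(C)C(C)(C)C)Cc1cccc(OC)c1C(=O)OC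
A7 | alternative 3 | 2-iodo-6-(methoxymethoxy)benzoic acid | COCOc1cccc(I)c1C(=O)O
A8 | alternative 3 | (3E,5E)-nonadeca-1,3,5-triene | CCCCCCCCCCCCC/C=C/C=C/C=C
A9 | alternative 3 | (3R)-3-[(1E,3E)-heptadeca-1,3-dien-1-yl]-8-(methoxymethoxy)-3,4-dihydro-1H-isochromen-1-one | CCCCCCCCCCCCC/C=C/C=C/[C@H]1Cc2cccc(OCOC)c2C(=O)O1
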